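The numbers in the tables were computed with made-up constants; the scatter is artificial.

The proposed steps forbid a product without a partner spent on it, so the reagent charge caps the product. I called D the least share of the solid reagent that must reach substrate for every substrate molecule to become product, charged substrates over charged reagent: 50.0% in this flask.

| flask | left-handed substrate | right-handed substrate | solid reagent | remark | time |
|---|---|---|---|---|---|
| Thursday's | 0.10 M | 0.10 M | 0.80 M | run made earlier |  |
| flask | 0.20 M | 0.20 M | 0.800 M |  | 30 min |

Thursday's run (percent of the left-handed substrate and right-handed substrate together charged)

| time / min | left-handed substrate / % | right-handed substrate / % | left-handed product / % |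
|---|---|---|---|
| 0.833 | 1.6 | 3.7 | 48.8 |
| 2.00 | 0 | 0 | 54.0 |
| 4.00 | 0 | 0.2 | 53.9 |
| 6.00 | 0 | 0.4 | 52.9 |

(readings scatter by 0.5 percentage points)

- partner is single-handed; left-handed substrate and right-handed substrate are mirror images of each other, charged as a racemate, each of them at the stated concentration
- given per volume of solution although it is solid: solid reagent
- steps that have been proposed: partner + left-handed substrate -> left-handed product; partner + right-handed substrate -> right-handed product; left-handed substrate <-> achiral form; right-handed substrate <-> achiral form; partner -> decomposed reagent; solid reagent <-> partner
- at the start none of the solid reagent is in solution
- what has gone into achiral form counts as reacted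
- an excess is the difference of the two amounts in percent of their sum
- an excess is below zero if the other one leads
- the handed part of partner does not stay in what it makes, so the products of the two hands are mirror images too

- part of the left-handed substrate and right-handed substrate charged together that has reacted at 30 min
- excess of left-handed product over right-handed product in the product at 30 min
- excess of right-handed substrate over left-handed substrate among what is left of the two at 30 min

At first this flask looked safe, with reagent at twice the substrates. But on Thursday's run D was 25.0%, so the substrates reading 0% and 0% at 2.00 min speak for a share of about that figure, not for this flask's higher one, and partner can also decompose. I still expected nearly complete conversion, though with less confidence, and allowed for a small remainder.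

The excess was harder. Thursday's readings at 0.833 min give right-handed over left-handed substrate of 39.6%, which is tempting. But these are small readings with a scatter of 0.5 percentage points, taken while substrate was falling. The proposed steps let the mirror images pass into each other through the achiral form, so I expected an excess near zero at 30 min.

The forecast gave 99.5%, 10% and 35%, saying “eS is poorly determined”. On the excess of substrate it and I differed.

The flask gives 99.0%, 9.14% and 0%.

    partner + left-handed substrate → left-handed product (k = 1.30 /M/s)
    partner + right-handed substrate → right-handed product (k = 0.740 /M/s)
    left-handed substrate ⇌ achiral form (K = 0.790, k = 0.0320 /s)
    right-handed substrate ⇌ achiral form (K = 0.790, k = 0.0320 /s)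
    partner → decomposed reagent (k = 0.0530 /s)
    solid reagent ⇌ partner, rate k6*(cs6 - [partner]) while solid is left; crystals form when [partner] > cs6 (solubility = 0.130 M, k = 0.190 /s)

In this flask the products took 49.3% of the solid reagent, just under D, while decomposed reagent reached 0.406 M. The relaxation half-life of right-handed substrate and achiral form, 0.159 min, both ways together, is far shorter than 30 min, and the substrates stand at 0.497% and 0.497%. In the neighbouring flask with 0.20 M of solid reagent, the limiting reagent with 0% left, D is 200%, which caps product at 50.0% of the charge, and the two products reach 41.2%.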